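**Plan**

Oxolane numbering: O1, C2 (3,4-dimethoxyphenyl), C3 and C4 (methyl), C5 (4-hydroxy-3,5-dimethoxyphenyl); the target is (2S,3S,4R,5R).
Retrosynthesis: remove the phenol benzyl group, cut C2–aryl (veratrole onto a lactol-derived oxocarbenium ion), take O1 out from between C2 and C5 (reverse Baeyer–Villiger), then cut C2–C3 and C4–C5 together in a (2+2).
Enabling feature: C3 and C4 with their cis methyl groups are cis-2-butene, and C5 with C2 are the α-carbon and carbonyl carbon of an arylketene, so the oxolane ring without O1 is a 2-aryl-3,4-dimethylcyclobutanone.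
Forward: the O-benzyl homosyringic amide of (2R,5R)-2,5-dimethylpyrrolidine gives a keteniminium ion that closes the cyclobutane ring with cis-2-butene; oxygen insertion expands it to the γ-lactone (oxolane ring); lactol formation, arylation at C2 and debenzylation follow.
Stereochemistry: C3/C4 are cis from the alkene geometry and get their absolute sense from the C2-symmetric auxiliary; C5 comes from base equilibration of the α-aryl ketone and retentive migration; C2 comes from attack of veratrole anti to both methyl groups.

Key step: step 3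

Assumption: the (2R,5R)-auxiliary is taken to be the enantiomer whose keteniminium ion gives the (3R,4S) methyl-bearing carbons of the cyclobutanone (model in step 3); if the opposite sense is found, (2S,5S)-2,5-dimethylpyrrolidine is used in the same sequence.

**Route**

Step 1
Reactants: 1 (4-hydroxy-3,5-dimethoxyphenyl)acetic acid; 2 benzyl bromide
Product: 3 [4-(benzyloxy)-3,5-dimethoxyphenyl]acetic acid
Conditions: BnBr (1.5 equiv), KOH (3 equiv), EtOH/H2O, reflux; then aq. HCl
Reagents that add atoms: none
Why: Williamson ether synthesis in which the phenoxide of the dianion is alkylated and any benzyl ester formed is saponified in the same hot alkaline medium, so that acidification should deliver the ether acid.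

Step 2
Reactants: 3 [4-(benzyloxy)-3,5-dimethoxyphenyl]acetic acid; 4 (2R,5R)-2,5-dimethylpyrrolidine
Product: 6 2-[4-(benzyloxy)-3,5-dimethoxyphenyl]-1-[(2R,5R)-2,5-dimethylpyrrolidin-1-yl]ethan-1-one, via acid chloride 5 (not isolated)
Conditions: (COCl)2, cat. DMF, CH2Cl2, 0 °C to rt; then 4, Et3N, CH2Cl2, 0 °C to rt
Reagents that add atoms: none
Why: Amide formation by N-acylation of the hindered secondary amine with the acid chloride, the most reliable activation for an α,α'-disubstituted pyrrolidine, with no stereocentre touched.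

Step 3
Reactants: 6 2-[4-(benzyloxy)-3,5-dimethoxyphenyl]-1-[(2R,5R)-2,5-dimethylpyrrolidin-1-yl]ethan-1-one; 7 cis-but-2-ene
Product: 11 (2R,3R,4S)-2-[4-(benzyloxy)-3,5-dimethoxyphenyl]-3,4-dimethylcyclobutan-1-one, via keteniminium triflate 8 (not isolated), via all-cis cyclobutaniminium triflate 9 (not isolated), via all-cis cyclobutanone 10 (not isolated)
Conditions: Tf2O, 2,6-di-tert-butyl-4-methylpyridine, 7 (excess, condensed), ClCH2CH2Cl, −20 to 60 °C, sealed tube; then H2O, aq. NaHCO3, rt; then Et3N, CH2Cl2, rt
Reagents that add atoms: water, O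
Why: Proposed new method: triflic anhydride O-activates amide 6 and the hindered pyridine removes the benzylic proton to give aryl aldoketeniminium triflate 8, whose central carbon is attacked by cis-2-butene in an asynchronous, alkene-suprafacial (2+2) cycloaddition that forms C2–C3 first and C4–C5 in the collapse that completes the four-membered ring (target numbering). The closest known reaction type is the keteniminium–alkene (2+2) cycloaddition of amides carrying C2-symmetric 2,5-disubstituted pyrrolidines, which has not been shown for an aryl-substituted aldoketeniminium ion adding to a gaseous acyclic cis-1,2-dialkylethylene under auxiliary control. The cyclobutane ring is closed by this intermolecular two-bond union, formally [π2s+π2a], and no other ring forms. The cis relationship of C3 and C4 is carried over from the alkene geometry, and their absolute configuration is set by the auxiliary: the alkene should reach the central carbon from the side of the keteniminium hydrogen and bond to the aryl-bearing carbon on the face remote from the nearer pyrrolidine methyl, with the aryl group endo as in ketene additions, giving all-cis iminium salt 9. Hydrolysis releases ketone 10 and the auxiliary, and triethylamine then epimerises only the more acidic α-aryl centre (the future C5) so that the aryl group stands trans to the neighbouring methyl in 11. The step needs face selectivity and a uniform endo orientation at once, since together they fix the methyl-bearing carbons, and these are secured by the C2-symmetric auxiliary, the size difference between aryl and hydrogen on the keteniminium carbon and a large excess of butene that outruns Friedel–Crafts capture of the cation by the arene.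

Step 4
Reactants: 11 (2R,3R,4S)-2-[4-(benzyloxy)-3,5-dimethoxyphenyl]-3,4-dimethylcyclobutan-1-one
Product: 12 (3S,4R,5R)-5-[4-(benzyloxy)-3,5-dimethoxyphenyl]-3,4-dimethyloxolan-2-one
Conditions: mCPBA, CH2Cl2, 0 °C to rt
Reagents that add atoms: 3-chloroperoxybenzoic acid (mCPBA), O=C(OO)c1cccc(Cl)c1
Why: Baeyer–Villiger oxidation of a strained cyclobutanone in which the secondary benzylic carbon should migrate in preference to the methyl-bearing carbon and does so with retention, so that O1 enters next to C5 and the 3,4-cis-4,5-trans lactone results.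

Step 5
Reactants: 12 (3S,4R,5R)-5-[4-(benzyloxy)-3,5-dimethoxyphenyl]-3,4-dimethyloxolan-2-one
Product: 13 (3S,4R,5R)-5-[4-(benzyloxy)-3,5-dimethoxyphenyl]-3,4-dimethyloxolan-2-ol (both anomers)
Conditions: i-Bu2AlH (DIBAL-H), CH2Cl2, −78 °C; aq. potassium sodium tartrate
Reagents that add atoms: none
Why: Partial reduction of a lactone to the lactol by DIBAL-H, where the tetrahedral aluminium alkoxide is stable at −78 °C and the non-basic conditions leave the epimerisable C3 centre untouched.

Step 6
Reactants: 13 (3S,4R,5R)-5-[4-(benzyloxy)-3,5-dimethoxyphenyl]-3,4-dimethyloxolan-2-ol; 14 veratrole (1,2-dimethoxybenzene)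
Product: 15 (2S,3S,4R,5R)-5-[4-(benzyloxy)-3,5-dimethoxyphenyl]-2-(3,4-dimethoxyphenyl)-3,4-dimethyloxolane
Conditions: 14 (5 equiv), BF3·OEt2 (0.3 equiv), CH2Cl2, −40 to 0 °C
Reagents that add atoms: none
Why: Friedel–Crafts alkylation of veratrole, para to a methoxy group, by the cyclic oxocarbenium ion formed from the lactol, in which the arene should add to the ring face opposite the two cis methyl groups and so set C2 trans to the C3 methyl, the arrangement that is also favoured thermodynamically.

Step 7
Reactants: 15 (2S,3S,4R,5R)-5-[4-(benzyloxy)-3,5-dimethoxyphenyl]-2-(3,4-dimethoxyphenyl)-3,4-dimethyloxolane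
Product: 16 (2S,3S,4R,5R)-2-(3,4-dimethoxyphenyl)-5-(4-hydroxy-3,5-dimethoxyphenyl)-3,4-dimethyloxolane (CNP0326872.1)
Conditions: H2 (1 atm), 10% Pd/C, EtOAc, rt
Reagents that add atoms: none
Why: Hydrogenolysis of the aryl benzyl ether over Pd/C under neutral conditions at atmospheric pressure, which should be faster than cleavage of the ring benzylic C–O bonds and touches no stereocentre.

**Compound list**

1 | (4-hydroxy-3,5-dimethoxyphenyl)acetic acid (homosyringic acid) | COc1cc(CC(=O)O)cc(OC)c1O | starting material
2 | benzyl bromide | BrCc1ccccc1 | starting material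
3 | [4-(benzyloxy)-3,5-dimethoxyphenyl]acetic acid | COc1cc(CC(=O)O)cc(OC)c1OCc1ccccc1 | intermediate
4 | (2R,5R)-2,5-dimethylpyrrolidine | C[C@@H]1CC[C@@H](C)N1 | starting material
5 | [4-(benzyloxy)-3,5-dimethoxyphenyl]acetyl chloride | COc1cc(CC(=O)Cl)cc(OC)c1OCc1ccccc1 | intermediate
6 | 2-[4-(benzyloxy)-3,5-dimethoxyphenyl]-1-[(2R,5R)-2,5-dimethylpyrrolidin-1-yl]ethan-1-one | O=C(Cc1cc(OC)c(OCc2ccccc2)c(OC)c1)N1[C@H](C)CC[C@H]1C | intermediate
7 | cis-but-2-ene | C/C=C\C | starting material
8 | (2R,5R)-1-{2-[4-(benzyloxy)-3,5-dimethoxyphenyl]ethenylidene}-2,5-dimethylpyrrolidin-1-ium trifluoromethanesulfonate | COc1cc(C=C=[N+]2[C@H](C)CC[C@H]2C)cc(OC)c1OCc1ccccc1.[O-]S(=O)(=O)C(F)(F)F | intermediate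
9 | (2R,5R)-1-{(2S,3R,4S)-2-[4-(benzyloxy)-3,5-dimethoxyphenyl]-3,4-dimethylcyclobutylidene}-2,5-dimethylpyrrolidin-1-ium trifluoromethanesulfonate (aryl cis to both methyls) | C[C@@H]1CC[C@@H](C)[N+]1=C1[C@H](c2cc(OC)c(OCc3ccccc3)c(OC)c2)[C@H](C)[C@@H]1C.[O-]S(=O)(=O)C(F)(F)F | intermediate
10 | (2S,3R,4S)-2-[4-(benzyloxy)-3,5-dimethoxyphenyl]-3,4-dimethylcyclobutan-1-one (all-cis) | O=C1[C@H](c2cc(OC)c(OCc3ccccc3)c(OC)c2)[C@H](C)[C@@H]1C | intermediate
11 | (2R,3R,4S)-2-[4-(benzyloxy)-3,5-dimethoxyphenyl]-3,4-dimethylcyclobutan-1-one (methyls cis, aryl trans to them) | O=C1[C@@H](c2cc(OC)c(OCc3ccccc3)c(OC)c2)[C@H](C)[C@@H]1C | intermediate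
12 | (3S,4R,5R)-5-[4-(benzyloxy)-3,5-dimethoxyphenyl]-3,4-dimethyloxolan-2-one | O=C1O[C@@H](c2cc(OC)c(OCc3ccccc3)c(OC)c2)[C@H](C)[C@@H]1C | intermediate
13 | (3S,4R,5R)-5-[4-(benzyloxy)-3,5-dimethoxyphenyl]-3,4-dimethyloxolan-2-ol (both anomers) | OC1O[C@@H](c2cc(OC)c(OCc3ccccc3)c(OC)c2)[C@H](C)[C@@H]1C | intermediate
14 | veratrole (1,2-dimethoxybenzene) | COc1ccccc1OC | starting material
15 | (2S,3S,4R,5R)-5-[4-(benzyloxy)-3,5-dimethoxyphenyl]-2-(3,4-dimethoxyphenyl)-3,4-dimethyloxolane | COc1ccc([C@H]2O[C@@H](c3cc(OC)c(OCc4ccccc4)c(OC)c3)[C@H](C)[C@@H]2C)cc1OC | intermediate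
16 | (2S,3S,4R,5R)-2-(3,4-dimethoxyphenyl)-5-(4-hydroxy-3,5-dimethoxyphenyl)-3,4-dimethyloxolane | COc1ccc([C@H]2O[C@@H](c3cc(OC)c(O)c(OC)c3)[C@H](C)[C@@H]2C)cc1OC | target

**Count and risks**

Total steps: 7. Longest linear sequence: 7 steps (1 to 16).

Step 3. The keteniminium ion may add only sluggishly to the gaseous alkene or be captured by its own electron-rich ring. More likely, incomplete face discrimination or a mixed endo/exo placement of the butene would be turned into loss of enantiomeric purity once the aryl centre is equilibrated. The fallback uses known reactions and does without the cycloaddition. It sets out from benzyl bromide 2, which O-benzylates commercial syringaldehyde (K2CO3, DMF) to 4-(benzyloxy)-3,5-dimethoxybenzaldehyde F1. Sc(OTf)3-catalysed anti-crotylation with the commercial chiral (E)-crotylchlorosilane of the trans-cyclohexane-1,2-diamine type (the enantiomer that adds to the Re face) should give (1R,2R)-1-[4-(benzyloxy)-3,5-dimethoxyphenyl]-2-methylbut-3-en-1-ol F2. Hydroboration with 9-BBN and NaOH/H2O2 work-up gives (1R,2R)-1-[4-(benzyloxy)-3,5-dimethoxyphenyl]-2-methylbutane-1,4-diol F3. TEMPO/PhI(OAc)2 oxidises the primary alcohol and the lactol that follows to (4R,5R)-5-[4-(benzyloxy)-3,5-dimethoxyphenyl]-4-methyloxolan-2-one F4. Enolate methylation (LiN(i-Pr)2, MeI, THF, −78 °C) anti to the C4 methyl gives (3R,4R,5R)-5-[4-(benzyloxy)-3,5-dimethoxyphenyl]-3,4-dimethyloxolan-2-one F5. A second deprotonation and kinetic protonation by 2,6-di-tert-butyl-4-methylphenol from the face opposite the C4 methyl should bring C3 into the cis configuration, and the route is rejoined at lactone 12.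

Step 6. Veratrole may be too weak a nucleophile, so that the lactol condenses with itself. The oxocarbenium ion may lose the C3 proton to an enol ether, with loss of the C3 configuration. The acid may ionise the benzylic C5–O bond and lead to ring-opened or aryltetralin products. The fallback sets out from lactol 13, which with commercial 3,4-dimethoxyphenylmagnesium bromide (3 equiv, THF, 0 °C) should give, through its open hydroxy-aldehyde form, (1RS,2S,3R,4R)-4-[4-(benzyloxy)-3,5-dimethoxyphenyl]-1-(3,4-dimethoxyphenyl)-2,3-dimethylbutane-1,4-diol F6. Acid-catalysed cyclodehydration (cat. p-toluenesulfonic acid, CH2Cl2, 0 °C) by way of the veratryl cation should close the ring with the new aryl group trans to the C3 methyl whatever the carbinol configuration, and the route is rejoined at benzyl ether 15.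

Step 4. The methyl-bearing carbon may migrate in competition, giving the regioisomeric lactone, or the peracid may attack the electron-rich ring. The fallback sets out from cyclobutanone 11. Irradiation in methanol (about 300 nm) should cause α-cleavage on the benzylic side and reclosure to the oxacarbene, which the solvent traps as (3S,4R,5R)-5-[4-(benzyloxy)-3,5-dimethoxyphenyl]-2-methoxy-3,4-dimethyloxolane F7 (anomer mixture, C5 retained). F7 is the methyl acetal of lactol 13 and is arylated with veratrole 14 under the conditions of step 6, so the route is rejoined at benzyl ether 15.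

**Further compounds**

F1 | step 3 | 4-(benzyloxy)-3,5-dimethoxybenzaldehyde | COc1cc(C=O)cc(OC)c1OCc1ccccc1
F2 | step 3 | (1R,2R)-1-[4-(benzyloxy)-3,5-dimethoxyphenyl]-2-methylbut-3-en-1-ol | O[C@@H](c1cc(OC)c(OCc2ccccc2)c(OC)c1)[C@H](C)C=C
F3 | step 3 | (1R,2R)-1-[4-(benzyloxy)-3,5-dimethoxyphenyl]-2-methylbutane-1,4-diol | O[C@@H](c1cc(OC)c(OCc2ccccc2)c(OC)c1)[C@H](C)CCO
F4 | step 3 | (4R,5R)-5-[4-(benzyloxy)-3,5-dimethoxyphenyl]-4-methyloxolan-2-one | O=C1O[C@@H](c2cc(OC)c(OCc3ccccc3)c(OC)c2)[C@H](C)C1
F5 | step 3 | (3R,4R,5R)-5-[4-(benzyloxy)-3,5-dimethoxyphenyl]-3,4-dimethyloxolan-2-one | O=C1O[C@@H](c2cc(OC)c(OCc3ccccc3)c(OC)c2)[C@H](C)[C@H]1C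
F6 | step 6 | (1RS,2S,3R,4R)-4-[4-(benzyloxy)-3,5-dimethoxyphenyl]-1-(3,4-dimethoxyphenyl)-2,3-dimethylbutane-1,4-diol | COc1ccc(C(O)[C@@H](C)[C@@H](C)[C@@H](O)c2cc(OC)c(OCc3ccccc3)c(OC)c2)cc1OC
F7 | step 4 | (3S,4R,5R)-5-[4-(benzyloxy)-3,5-dimethoxyphenyl]-2-methoxy-3,4-dimethyloxolane (both anomers) | COC1O[C@@H](c2cc(OC)c(OCc3ccccc3)c(OC)c2)[C@H](C)[C@@H]1C
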